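**Plan**
- Retrosynthesis first cuts the fifteen O–alkyl bonds (global dealkylation) and traces the ring A C4 and ring E C3 hydroxyls back to formyl groups; rings are lettered A to G from the 2,4,6-trihydroxyphenyl end.
- The D–E diaryl ether is cut next, giving a ring A–D phenol and a ring E–G aryl iodide; the A–B and B–C ethers are each cut to a phenol plus 4-bromo-3,5-dimethoxybenzaldehyde, and the E–F and F–G ethers to a phenol plus an arylboronic acid.
- Ring C has oxygen on five adjacent carbons (aryloxy at C1 and C6, hydroxyl at C3, C4 and C5) and a single CH at C2. Four of these carbons with their oxygens map onto a squarate and C2/C3 onto an alkoxyvinyl unit, so ring C is cut at C1–C2 to a cyclobutenone that already carries the ring D ether.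
- Forward: squaric acid gives a mixed aryl methyl squarate, then the ethoxyvinyl carbinol and its methyl ether; thermolysis closes ring C (rings C–D). Ring B and then ring A are added, ring D is unmasked, the E–G iodide is joined, and Dakin oxidation and BBr3 finish the synthesis.
- The target has no stereocentre; the one racemic carbon of the cyclobutenone becomes aromatic in the ring-forming step.

Key step: step 8

Assumption: 4-bromo-3,5-dimethoxybenzaldehyde, 4-bromo-2,6-dimethoxyphenol, (3,4,5-trimethoxyphenyl)boronic acid and 5-iodovanillin are taken as purchasable. The ring D oxygen is masked as a methoxymethyl (MOM) ether rather than a benzyl ether, because it must later be unmasked in the presence of a formyl group.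

**Route**

Step 1
Reactants: 1 squaric acid
Product: 2 squaric acid dichloride (3,4-dichlorocyclobut-3-ene-1,2-dione)
Conditions: (COCl)2, cat. DMF, 1,2-dichloroethane, 50 °C
Reagents that add atoms: oxalyl chloride, O=C(Cl)C(Cl)=O
Why: Vilsmeier-type activation converts both vinylogous acid hydroxyls into the vinylogous acid chloride, the usual entry to squarate electrophiles.

Step 2
Reactants: 2 squaric acid dichloride
Product: 3 3-chloro-4-methoxycyclobut-3-ene-1,2-dione
Conditions: MeOH (1.0 equiv), Et2O, 0 °C to rt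
Reagents that add atoms: methanol, CO
Why: Addition–elimination of one equivalent of methanol at the vinylogous acyl chloride should stop at the ester chloride, since the first methoxy donor deactivates the ring towards a second substitution.

Step 3
Reactants: 4 syringaldehyde
Product: 5 3,5-dimethoxy-4-(methoxymethoxy)benzaldehyde
Conditions: NaH, THF/DMF, 0 °C; MOMCl, 0 °C to rt
Reagents that add atoms: chloromethyl methyl ether, COCCl
Why: Williamson-type O-alkylation of the phenoxide gives an acetal that tolerates base, organolithium, heat and peracid and is later removed by dilute acid without harm to a formyl group.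

Step 4
Reactants: 5 3,5-dimethoxy-4-(methoxymethoxy)benzaldehyde
Product: 7 3,5-dimethoxy-4-(methoxymethoxy)phenol, via aryl formate 6 (not isolated)
Conditions: mCPBA, CH2Cl2, 0 °C to rt; then cat. K2CO3, MeOH, rt
Reagents that add atoms: mCPBA (3-chloroperoxybenzoic acid), OOC(=O)c1cccc(Cl)c1
Why: Baeyer–Villiger (Dakin-type) oxidation, in which the electron-rich aryl group migrates in the Criegee intermediate and the resulting formate is cleaved by mild methanolysis.

Step 5
Reactants: 7 3,5-dimethoxy-4-(methoxymethoxy)phenol; 3 3-chloro-4-methoxycyclobut-3-ene-1,2-dione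
Product: 8 3-[3,5-dimethoxy-4-(methoxymethoxy)phenoxy]-4-methoxycyclobut-3-ene-1,2-dione
Conditions: 7, NaH, THF, 0 °C; then 3, −78 to −20 °C
Reagents that add atoms: none
Why: Vinylogous acyl substitution (addition–elimination) in which the phenoxide displaces chloride, a far better leaving group than methoxide, to give the mixed aryl methyl squarate.

Step 6
Reactants: 8 mixed aryl methyl squarate; 9 ethyl vinyl ether
Product: 10 racemic 2-[3,5-dimethoxy-4-(methoxymethoxy)phenoxy]-4-(1-ethoxyvinyl)-4-hydroxy-3-methoxycyclobut-2-en-1-one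
Conditions: 9, t-BuLi, THF, −78 to 0 °C; recool, add to 8, THF, −78 °C; aq. NH4Cl at −78 °C
Reagents that add atoms: none
Why: 1,2-Addition of 1-ethoxyvinyllithium should occur at the carbonyl conjugated to the weaker aryloxy donor and flanked by the small methoxy-bearing carbon (the more ketone-like carbonyl, as in additions to unsymmetrical squarates); the new quaternary carbinol forms as a racemate and needs no control because it is lost in step 8.

Step 7
Reactants: 10 racemic ethoxyvinyl carbinol
Product: 11 racemic 2-[3,5-dimethoxy-4-(methoxymethoxy)phenoxy]-4-(1-ethoxyvinyl)-3,4-dimethoxycyclobut-2-en-1-one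
Conditions: MeI (excess), Ag2O, MeCN, rt, dark
Reagents that add atoms: iodomethane, CI
Why: Ag2O-promoted O-methylation of the tertiary 4-hydroxycyclobutenone under essentially neutral conditions avoids the alkoxide-accelerated ring opening that a strong base would provoke.

Step 8
Reactants: 11 racemic 4-(1-ethoxyvinyl)-4-methoxycyclobutenone
Product: 14 2-[3,5-dimethoxy-4-(methoxymethoxy)phenoxy]-5-ethoxy-3,4-dimethoxyphenol, via Z-dienylketene 12 (not isolated), via cyclohexa-2,4-dienone 13 (not isolated)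
Conditions: degassed p-xylene (about 0.01 M), 138 °C, base-washed glassware
Reagents that add atoms: none
Why: Heating opens the cyclobutenone by conrotatory 4π electrocyclic cleavage of the C1–C4 bond to the Z-dienylketene 12. Ring C then closes by a thermally allowed disrotatory 6π electrocyclisation in which the ketene carbon bonds to the terminal CH2 of the ethoxyvinyl group (the ring C C1–C2 bond), and the cyclohexa-2,4-dienone 13 enolises irreversibly to the phenol. The closest known reaction type is the Moore rearrangement of squarate-derived 4-alkenyl-4-alkoxycyclobutenones to mono-protected hydroquinones. No stereocentre is created, and the racemic quaternary carbon of 11 becomes the aromatic C4 of ring C. The step needs torquoselectivity, which the 4-methoxy donor supplies by rotating outward so that the ethoxyvinyl group turns inward, cis to the ketene; the oxygen pattern was fixed beforehand by the site-selective addition of step 6. Neutral, acid-free conditions keep the enol ether and the MOM acetal intact, and the only free hydroxyl formed is the C1 oxygen needed for the bond to ring B.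

Step 9
Reactants: 14 ring C–D phenol; 15 4-bromo-3,5-dimethoxybenzaldehyde
Product: 16 4-{2-[3,5-dimethoxy-4-(methoxymethoxy)phenoxy]-5-ethoxy-3,4-dimethoxyphenoxy}-3,5-dimethoxybenzaldehyde (rings B–C–D)
Conditions: CuI (cat.), picolinic acid (cat.), K3PO4, DMSO, 90–100 °C, Ar
Reagents that add atoms: none
Why: Ullmann-type copper-catalysed O-arylation with a picolinate ligand suited to ortho-substituted partners, in which the para-formyl group activates the methoxy-flanked C–Br bond and serves as the masked ring B hydroxyl.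

Step 10
Reactants: 16 rings B–C–D aldehyde
Product: 18 4-{2-[3,5-dimethoxy-4-(methoxymethoxy)phenoxy]-5-ethoxy-3,4-dimethoxyphenoxy}-3,5-dimethoxyphenol, via aryl formate 17 (not isolated)
Conditions: mCPBA, CH2Cl2, 0 °C to rt; then cat. K2CO3, MeOH, rt
Reagents that add atoms: mCPBA (3-chloroperoxybenzoic acid), OOC(=O)c1cccc(Cl)c1
Why: Baeyer–Villiger (Dakin-type) oxidation of a para-aryloxy benzaldehyde, whose electron-rich aryl group migrates to give the formate and, after methanolysis, the ring B C1 phenol.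

Step 11
Reactants: 18 rings B–C–D phenol; 15 4-bromo-3,5-dimethoxybenzaldehyde
Product: 19 4-(4-{2-[3,5-dimethoxy-4-(methoxymethoxy)phenoxy]-5-ethoxy-3,4-dimethoxyphenoxy}-3,5-dimethoxyphenoxy)-3,5-dimethoxybenzaldehyde (rings A–D)
Conditions: CuI (cat.), picolinic acid (cat.), K3PO4, DMSO, 90–100 °C, Ar
Reagents that add atoms: none
Why: The same Ullmann-type O-arylation, here with an unhindered phenol, installs ring A with its C4 oxygen held as a formyl group that is inert to the later coupling.

Step 12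
Reactants: 19 rings A–D aldehyde
Product: 20 4-{4-[5-ethoxy-2-(4-hydroxy-3,5-dimethoxyphenoxy)-3,4-dimethoxyphenoxy]-3,5-dimethoxyphenoxy}-3,5-dimethoxybenzaldehyde
Conditions: 2 M aq. HCl (cat.), THF, 45 °C
Reagents that add atoms: none
Why: Acid-catalysed acetal hydrolysis removes the MOM group and frees the ring D C4 hydroxyl, while aryl alkyl ethers, diaryl ethers and the formyl group are stable to dilute acid.

Step 13
Reactants: 21 4-bromo-2,6-dimethoxyphenol; 22 (3,4,5-trimethoxyphenyl)boronic acid
Product: 23 5-bromo-1,3-dimethoxy-2-(3,4,5-trimethoxyphenoxy)benzene (rings F–G)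
Conditions: Cu(OAc)2, pyridine, 4 Å molecular sieves, CH2Cl2, air, rt
Reagents that add atoms: none
Why: Chan–Lam–Evans oxidative coupling with divalent copper joins a doubly ortho-substituted phenol to an unhindered electron-rich arylboronic acid at room temperature, and the para bromine blocks oxidative phenol dimerisation and is not touched.

Step 14
Reactants: 23 rings F–G bromide
Product: 24 [3,5-dimethoxy-4-(3,4,5-trimethoxyphenoxy)phenyl]boronic acid
Conditions: n-BuLi, THF, −78 °C; B(OiPr)3, −78 °C to rt; aq. HCl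
Reagents that add atoms: triisopropyl borate, CC(C)OB(OC(C)C)OC(C)C; water, O
Why: Bromine–lithium exchange outpaces ortho-metalation at −78 °C, and trapping of the aryllithium with the borate followed by hydrolysis gives the boronic acid.

Step 15
Reactants: 24 rings F–G boronic acid; 25 5-iodovanillin (4-hydroxy-3-iodo-5-methoxybenzaldehyde)
Product: 26 4-[3,5-dimethoxy-4-(3,4,5-trimethoxyphenoxy)phenoxy]-3-iodo-5-methoxybenzaldehyde (rings E–G)
Conditions: Cu(OAc)2, pyridine, 4 Å molecular sieves, CH2Cl2, air, rt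
Reagents that add atoms: none
Why: Chan–Lam–Evans coupling is established for acidic ortho-iodophenols, and the carbon–iodine bond and the formyl group survive divalent copper at room temperature.

Step 16
Reactants: 20 rings A–D phenol; 26 rings E–G iodide
Product: 27 4-{4-[2-(4-{2-[3,5-dimethoxy-4-(3,4,5-trimethoxyphenoxy)phenoxy]-5-formyl-3-methoxyphenoxy}-3,5-dimethoxyphenoxy)-5-ethoxy-3,4-dimethoxyphenoxy]-3,5-dimethoxyphenoxy}-3,5-dimethoxybenzaldehyde (rings A–G dialdehyde)
Conditions: CuI, picolinic acid, K3PO4, DMSO, 90–100 °C, Ar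
Reagents that add atoms: none
Why: Ullmann-type copper-catalysed O-arylation of a 2,6-dimethoxyphenol with an ortho-substituted aryl iodide, the partner class for which the CuI/picolinic acid system is suited, with one phenol and one iodide as the only reactive sites.

Step 17
Reactants: 27 rings A–G dialdehyde
Product: 29 4-{4-[2-(4-{2-[3,5-dimethoxy-4-(3,4,5-trimethoxyphenoxy)phenoxy]-5-hydroxy-3-methoxyphenoxy}-3,5-dimethoxyphenoxy)-5-ethoxy-3,4-dimethoxyphenoxy]-3,5-dimethoxyphenoxy}-3,5-dimethoxyphenol, via bis-formate 28 (not isolated)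
Conditions: mCPBA (excess), CH2Cl2, 0 °C to rt; then cat. K2CO3, MeOH, rt
Reagents that add atoms: mCPBA (3-chloroperoxybenzoic acid), OOC(=O)c1cccc(Cl)c1
Why: Twofold Baeyer–Villiger (Dakin-type) oxidation, both formyl groups sitting para to an aryloxy donor so that aryl migration is favoured, turns them into the ring A C4 and ring E C3 hydroxyls.

Step 18
Reactants: 29 rings A–G diphenol
Product: 30 CNP0351377.0 (the heptaaryl hexaether with seventeen free hydroxyls)
Conditions: BBr3 (excess), CH2Cl2, −78 °C to rt, Ar; then H2O, 0 °C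
Reagents that add atoms: none
Why: Lewis-acid dealkylation with BBr3 cleaves the fourteen methyl ethers and the ethyl ether by bromide attack at the alkyl carbon and leaves the six diaryl ether bonds untouched.

**Compound list**
1 | squaric acid (3,4-dihydroxycyclobut-3-ene-1,2-dione) | OC1=C(O)C(=O)C1=O | starting material
2 | squaric acid dichloride (3,4-dichlorocyclobut-3-ene-1,2-dione) | ClC1=C(Cl)C(=O)C1=O | intermediate
3 | 3-chloro-4-methoxycyclobut-3-ene-1,2-dione | COC1=C(Cl)C(=O)C1=O | intermediate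
4 | syringaldehyde (4-hydroxy-3,5-dimethoxybenzaldehyde) | COc1cc(C=O)cc(OC)c1O | starting material
5 | 3,5-dimethoxy-4-(methoxymethoxy)benzaldehyde | COCOc1c(OC)cc(C=O)cc1OC | intermediate
6 | 3,5-dimethoxy-4-(methoxymethoxy)phenyl formate | COCOc1c(OC)cc(OC=O)cc1OC | intermediate (not isolated)
7 | 3,5-dimethoxy-4-(methoxymethoxy)phenol | COCOc1c(OC)cc(O)cc1OC | intermediate
8 | 3-[3,5-dimethoxy-4-(methoxymethoxy)phenoxy]-4-methoxycyclobut-3-ene-1,2-dione | COCOc1c(OC)cc(OC2=C(OC)C(=O)C2=O)cc1OC | intermediate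
9 | ethyl vinyl ether | C=COCC | starting material
10 | racemic 2-[3,5-dimethoxy-4-(methoxymethoxy)phenoxy]-4-(1-ethoxyvinyl)-4-hydroxy-3-methoxycyclobut-2-en-1-one | C=C(OCC)C1(O)C(OC)=C(Oc2cc(OC)c(OCOC)c(OC)c2)C1=O | intermediate
11 | racemic 2-[3,5-dimethoxy-4-(methoxymethoxy)phenoxy]-4-(1-ethoxyvinyl)-3,4-dimethoxycyclobut-2-en-1-one | C=C(OCC)C1(OC)C(OC)=C(Oc2cc(OC)c(OCOC)c(OC)c2)C1=O | intermediate
12 | (3Z)-2-[3,5-dimethoxy-4-(methoxymethoxy)phenoxy]-5-ethoxy-3,4-dimethoxyhexa-1,3,5-trien-1-one (dienylketene) | C=C(OCC)/C(OC)=C(OC)\C(Oc1cc(OC)c(OCOC)c(OC)c1)=C=O | intermediate (not isolated)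
13 | 2-[3,5-dimethoxy-4-(methoxymethoxy)phenoxy]-5-ethoxy-3,4-dimethoxycyclohexa-2,4-dien-1-one | CCOC1=C(OC)C(OC)=C(Oc2cc(OC)c(OCOC)c(OC)c2)C(=O)C1 | intermediate (not isolated)
14 | 2-[3,5-dimethoxy-4-(methoxymethoxy)phenoxy]-5-ethoxy-3,4-dimethoxyphenol | CCOc1cc(O)c(Oc2cc(OC)c(OCOC)c(OC)c2)c(OC)c1OC | intermediate
15 | 4-bromo-3,5-dimethoxybenzaldehyde | COc1cc(C=O)cc(OC)c1Br | starting material
16 | 4-{2-[3,5-dimethoxy-4-(methoxymethoxy)phenoxy]-5-ethoxy-3,4-dimethoxyphenoxy}-3,5-dimethoxybenzaldehyde | CCOc1cc(Oc2c(OC)cc(C=O)cc2OC)c(Oc2cc(OC)c(OCOC)c(OC)c2)c(OC)c1OC | intermediate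
17 | 4-{2-[3,5-dimethoxy-4-(methoxymethoxy)phenoxy]-5-ethoxy-3,4-dimethoxyphenoxy}-3,5-dimethoxyphenyl formate | CCOc1cc(Oc2c(OC)cc(OC=O)cc2OC)c(Oc2cc(OC)c(OCOC)c(OC)c2)c(OC)c1OC | intermediate (not isolated)
18 | 4-{2-[3,5-dimethoxy-4-(methoxymethoxy)phenoxy]-5-ethoxy-3,4-dimethoxyphenoxy}-3,5-dimethoxyphenol | CCOc1cc(Oc2c(OC)cc(O)cc2OC)c(Oc2cc(OC)c(OCOC)c(OC)c2)c(OC)c1OC | intermediate
19 | 4-(4-{2-[3,5-dimethoxy-4-(methoxymethoxy)phenoxy]-5-ethoxy-3,4-dimethoxyphenoxy}-3,5-dimethoxyphenoxy)-3,5-dimethoxybenzaldehyde | CCOc1cc(Oc2c(OC)cc(Oc3c(OC)cc(C=O)cc3OC)cc2OC)c(Oc2cc(OC)c(OCOC)c(OC)c2)c(OC)c1OC | intermediate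
20 | 4-{4-[5-ethoxy-2-(4-hydroxy-3,5-dimethoxyphenoxy)-3,4-dimethoxyphenoxy]-3,5-dimethoxyphenoxy}-3,5-dimethoxybenzaldehyde | CCOc1cc(Oc2c(OC)cc(Oc3c(OC)cc(C=O)cc3OC)cc2OC)c(Oc2cc(OC)c(O)c(OC)c2)c(OC)c1OC | intermediate
21 | 4-bromo-2,6-dimethoxyphenol | COc1cc(Br)cc(OC)c1O | starting material
22 | (3,4,5-trimethoxyphenyl)boronic acid | COc1cc(B(O)O)cc(OC)c1OC | starting material
23 | 5-bromo-1,3-dimethoxy-2-(3,4,5-trimethoxyphenoxy)benzene | COc1cc(Br)cc(OC)c1Oc1cc(OC)c(OC)c(OC)c1 | intermediate
24 | [3,5-dimethoxy-4-(3,4,5-trimethoxyphenoxy)phenyl]boronic acid | COc1cc(B(O)O)cc(OC)c1Oc1cc(OC)c(OC)c(OC)c1 | intermediate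
25 | 5-iodovanillin (4-hydroxy-3-iodo-5-methoxybenzaldehyde) | COc1cc(C=O)cc(I)c1O | starting material
26 | 4-[3,5-dimethoxy-4-(3,4,5-trimethoxyphenoxy)phenoxy]-3-iodo-5-methoxybenzaldehyde | COc1cc(C=O)cc(I)c1Oc1cc(OC)c(Oc2cc(OC)c(OC)c(OC)c2)c(OC)c1 | intermediate
27 | 4-{4-[2-(4-{2-[3,5-dimethoxy-4-(3,4,5-trimethoxyphenoxy)phenoxy]-5-formyl-3-methoxyphenoxy}-3,5-dimethoxyphenoxy)-5-ethoxy-3,4-dimethoxyphenoxy]-3,5-dimethoxyphenoxy}-3,5-dimethoxybenzaldehyde | CCOc1cc(Oc2c(OC)cc(Oc3c(OC)cc(C=O)cc3OC)cc2OC)c(Oc4cc(OC)c(Oc5cc(C=O)cc(OC)c5Oc6cc(OC)c(Oc7cc(OC)c(OC)c(OC)c7)c(OC)c6)c(OC)c4)c(OC)c1OC | intermediate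
28 | bis-formate of 27 (each formyl group replaced by a formyloxy group) | CCOc1cc(Oc2c(OC)cc(Oc3c(OC)cc(OC=O)cc3OC)cc2OC)c(Oc4cc(OC)c(Oc5cc(OC=O)cc(OC)c5Oc6cc(OC)c(Oc7cc(OC)c(OC)c(OC)c7)c(OC)c6)c(OC)c4)c(OC)c1OC | intermediate (not isolated)
29 | 4-{4-[2-(4-{2-[3,5-dimethoxy-4-(3,4,5-trimethoxyphenoxy)phenoxy]-5-hydroxy-3-methoxyphenoxy}-3,5-dimethoxyphenoxy)-5-ethoxy-3,4-dimethoxyphenoxy]-3,5-dimethoxyphenoxy}-3,5-dimethoxyphenol | CCOc1cc(Oc2c(OC)cc(Oc3c(OC)cc(O)cc3OC)cc2OC)c(Oc4cc(OC)c(Oc5cc(O)cc(OC)c5Oc6cc(OC)c(Oc7cc(OC)c(OC)c(OC)c7)c(OC)c6)c(OC)c4)c(OC)c1OC | intermediate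
30 | CNP0351377.0 (rings A–G heptaaryl hexaether, all seventeen oxygens as free hydroxyls) | Oc1cc(O)c(Oc2cc(O)c(Oc3cc(O)c(O)c(O)c3Oc3cc(O)c(Oc4cc(O)cc(O)c4Oc4cc(O)c(Oc5cc(O)c(O)c(O)c5)c(O)c4)c(O)c3)c(O)c2)c(O)c1 | target

**Summary**
Total steps: 18. Longest linear sequence: 13 steps (steps 1, 2, 5–12, 16–18 from squaric acid; the same length from syringaldehyde through steps 3–12, 16–18).

Steps most likely to fail:

1. Step 16. Both partners are ortho-flanked, so C–O bond formation at copper may stall, with protodeiodination of the iodide or oxidative degradation of the electron-rich phenolate taking over. Fallback: reverse the role of ring E from electrophile to boron partner. Starting from iodide 26, Miyaura borylation (Pd(dppf)Cl2, bis(pinacolato)diboron, KOAc, dioxane, 80 °C) would give the ring E–G pinacol boronate F1. A Chan–Lam–Evans coupling of this boronate with phenol 20 (Cu(OAc)2, pyridine, molecular sieves, air, rt) would then return to the route at dialdehyde 27.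

2. Step 9. Substitution at the bromine-bearing carbon flanked by two methoxy groups, by a phenol that itself carries an ortho aryloxy group, may be slow, and reductive debromination may compete. Fallback: exchange the roles of the two rings. Starting from phenol 14, Tf2O/pyridine would give the ring C–D aryl triflate F2, and Miyaura borylation (Pd(dppf)Cl2, bis(pinacolato)diboron, KOAc) would give the ring C–D pinacol boronate F3. Chan–Lam–Evans coupling of this boronate with syringaldehyde 4 (Cu(OAc)2, pyridine, air) would rejoin the route at aldehyde 16.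

3. Step 6. The organolithium may fail to discriminate between the two carbonyl groups, or may add to the aryloxy-bearing carbon with loss of aryloxide. Fallback: remove the need for site selectivity. Starting from dichloride 2 and two equivalents of the sodium salt of phenol 7, the symmetrical diaryl squarate F4 would be made. Addition of 1-ethoxyvinyllithium to either of its equivalent carbonyls would give the racemic bis(aryloxy) carbinol F5, and Ag2O/MeI would give the racemic bis(aryloxy) methyl ether F6. One equivalent of NaOMe in MeOH/THF at low temperature would then replace the aryloxy group on the β-carbon of the enone by addition–elimination (vinylogous transesterification), arriving at cyclobutenone 11.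

Further compounds
F1 | step 16 | 4-[3,5-dimethoxy-4-(3,4,5-trimethoxyphenoxy)phenoxy]-3-methoxy-5-(4,4,5,5-tetramethyl-1,3,2-dioxaborolan-2-yl)benzaldehyde | COc1cc(C=O)cc(B2OC(C)(C)C(C)(C)O2)c1Oc1cc(OC)c(Oc2cc(OC)c(OC)c(OC)c2)c(OC)c1
F2 | step 9 | 2-[3,5-dimethoxy-4-(methoxymethoxy)phenoxy]-5-ethoxy-3,4-dimethoxyphenyl trifluoromethanesulfonate | CCOc1cc(OS(=O)(=O)C(F)(F)F)c(Oc2cc(OC)c(OCOC)c(OC)c2)c(OC)c1OC
F3 | step 9 | 2-{2-[3,5-dimethoxy-4-(methoxymethoxy)phenoxy]-5-ethoxy-3,4-dimethoxyphenyl}-4,4,5,5-tetramethyl-1,3,2-dioxaborolane | CCOc1cc(B2OC(C)(C)C(C)(C)O2)c(Oc2cc(OC)c(OCOC)c(OC)c2)c(OC)c1OC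
F4 | step 6 | 3,4-bis[3,5-dimethoxy-4-(methoxymethoxy)phenoxy]cyclobut-3-ene-1,2-dione | COCOc1c(OC)cc(OC2=C(Oc3cc(OC)c(OCOC)c(OC)c3)C(=O)C2=O)cc1OC
F5 | step 6 | racemic 2,3-bis[3,5-dimethoxy-4-(methoxymethoxy)phenoxy]-4-(1-ethoxyvinyl)-4-hydroxycyclobut-2-en-1-one | C=C(OCC)C1(O)C(Oc2cc(OC)c(OCOC)c(OC)c2)=C(Oc2cc(OC)c(OCOC)c(OC)c2)C1=O
F6 | step 6 | racemic 2,3-bis[3,5-dimethoxy-4-(methoxymethoxy)phenoxy]-4-(1-ethoxyvinyl)-4-methoxycyclobut-2-en-1-one | C=C(OCC)C1(OC)C(Oc2cc(OC)c(OCOC)c(OC)c2)=C(Oc2cc(OC)c(OCOC)c(OC)c2)C1=O
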